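(The earlier runs and the new flask are simulated for substances that don't exist; scatter was added.)

I decide to reckon this flask from the zero of the scale. A catalyst with no preference between the mirror substrates has selectivity factor s equal to one, where s is ln(left-handed substrate left) over ln(right-handed substrate left), each as a fraction of its own charge.

in all of them: left-handed substrate 0.10 M; right-handed substrate 0.10 M; free catalyst 0.20 mM

| run | coupling partner | protic impurity | stray impurity | remark | time |
|---|---|---|---|---|---|
| ash | 0.11 M | 5 mM | 14 µM | run made earlier |  |
| larch | 0.11 M | 5 mM | 32 µM | run made earlier |  |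
| birch | 0.11 M | 2.5 mM | 21 µM | run made earlier |  |
| flask | 0.110 M | 5.00 mM | 21 µM |  | 30 h |

| run | time / h | left-handed substrate / % | right-handed substrate / % |
|---|---|---|---|
| ash | 2.00 | 42 | 47 |
| ash | 6.00 | 38 | 41 |
| ash | 10.0 | 32 | 38 |
| ash | 15.0 | 29 | 36 |
| ash | 20.0 | 28 | 39 |
| ash | 30.0 | 26 | 33 |
| ash | 40.0 | 22 | 37 |
| larch | 3.00 | 49 | 44 |
| larch | 4.00 | 43 | 44 |
| larch | 6.00 | 42 | 44 |
| larch | 10.0 | 34 | 43 |
| larch | 15.0 | 33 | 41 |
| larch | 25.0 | 28 | 35 |
| larch | 40.0 | 25 | 36 |
| birch | 3.00 | 41 | 46 |
| birch | 10.0 | 36 | 41 |
| birch | 15.0 | 31 | 41 |
| birch | 25.0 | 30 | 37 |
| birch | 40.0 | 22 | 31 |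

(readings scatter by 2 percentage points)

- free catalyst is single-handed; left-handed substrate and right-handed substrate are mirror images of each other, charged as a racemate, each of them at the stated concentration
- the numbers in the tables scatter by 2 percentage points (one standard deviation)
- an excess is the difference of the two amounts in percent of their sum
- an excess is below zero if the other one leads

1. part of the left-handed substrate and right-handed substrate charged together that has reacted at 30 h
2. excess of left-handed product over right-handed product in the product at 30 h
3. excess of right-handed substrate over left-handed substrate among what is left of the two at 30 h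

Pooling the last two readings of each earlier run, I read:

s = 1.87

g = (s − 1)/(s + 1) = 0.303

I call g the lever, the distance from that zero. Taking the geometric mean of what is left as 1 − c gives:

eS ≈ g·ln(1/(1 − c)), and eP = eS·(1 − c)/c

At one partner per turn, the partner charge caps c at 55.0%. I tighten this with the readings, taking it that c only rises and that more stray impurity does not speed a run. This flask carries more stray impurity than ash and less than larch, at the protic charge of both. So larch at 25.0 h gives a floor of 37.0%, and ash at 40.0 h a ceiling of 41.0%, both readings with their scatter. The lever turns these into eS from 14.0% to 16.0%, and eP from 23.9% down to 23.0%.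

The forecast says the flask “should fall between them” and gives 38%, 24% and 14.5%. Its c and eS lie inside my bracket, and its eP stands just above my range.

The flask gives 39.6%, 22.9% and 15.0%, with c and eS inside the bracket, and eP just below my range.

    coupling partner + free catalyst + left-handed substrate → free catalyst + left-handed product (k = 2710 /M²/h)
    coupling partner + free catalyst + right-handed substrate → free catalyst + right-handed product (k = 1480 /M²/h)
    coupling partner + protic impurity → quenched reagent (k = 5.83 /M/h)
    2 coupling partner → homo dimer (k = 0.0454 /M/h)
    free catalyst + stray impurity → spent catalyst (k = 1.41 × 10⁵ /M/h)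

A neighbour flask with 3.4 × 10⁻⁴ M of free catalyst, all else as in this recipe, reaches c = 46.5% at 30 h, above the ceiling. The same lever on that c gives eS 19.0% and eP 21.9%. The neighbour gives eP 21.5% and eS 18.6%.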